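The route rests on cutting the C3–C12 bond of the γ-lactone (ring C). The feature exploited is the C3–H bond of cyclopentane ring B that lies cis to the C2 oxygen: a diazoacetate on that oxygen holds its carbene carbon 1,5 to this hydrogen, so a single dirhodium-catalysed C–H insertion makes C3–C12, closes ring C cis-fused and sets C3. The precursor is a spiro[4.5]dec-6-en-2-yl diazoacetate whose ring A already carries the C10 methyl, the trans C8/C9 diol as acetonide and C11 as a 4-methoxybenzyl ether; its spiro centre comes from double alkylation of an (R)-5-methylcyclohexenone with an (S)-butanetriol-derived diiodide.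

Key step: step 16

Remark on locants: ring B is C1 (CH2), C2 (CH–O), C3, C4; the spiro carbon is C5; ring A is C6–C10 (C6=C7, C8–O, C9–O, C10–CH3); C11 is the carbon on C6; C12 and C13 are the lactone α-carbon and carbonyl carbon.

Remark on faces: β is the face of ring A that carries the C10 methyl; from the spiro enone of step 5 onward C4 is β, C1 is α, and the C2 oxygen lies on the face of ring B turned toward C6.

Remark on abbreviations: TBS = tert-butyldimethylsilyl; PMB = 4-methoxybenzyl; Rh2(5R-MEPY)4 = dirhodium tetrakis[methyl (5R)-2-oxopyrrolidine-5-carboxylate].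

Remark on the precursor: C11 is carried as a PMB ether, at the oxidation level of the target, so that no carbonyl has to be reduced beside the lactone after the key step. The 8β,9α-diol is trans, so its acetonide is a strained trans-fused dioxolane; it is chosen because it is inert to fluoride (release of C2–OH) and to DDQ (release of C11–OH) and hydrolyses in weak acid at the end.

Assumption: the (S,R,R) phosphoramidite is taken to give the (R)-enone in step 4 and the (5R) rhodium carboxamidate to be the matched catalyst in step 16; if either sense proves opposite, the mirror-image ligand is used in the same way.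

Step 1
Reactants: 1 (S)-butane-1,2,4-triol
Product: 2 (S)-2-hydroxybutane-1,4-diyl bis(4-methylbenzenesulfonate)
Conditions: TsCl (2.05 equiv), pyridine, CH2Cl2, −20 → 0 °C
Reagents that add atoms: 4-toluenesulfonyl chloride, Cc1ccc(cc1)S(Cl)(=O)=O
Why: Chemoselective O-sulfonylation, since the two primary hydroxyls react far faster than the flanked secondary one at low temperature and the C2 stereocentre is not touched.

Step 2
Reactants: 2 (S)-2-hydroxybutane-1,4-diyl bis(4-methylbenzenesulfonate)
Product: 3 (S)-2-[(tert-butyldimethylsilyl)oxy]butane-1,4-diyl bis(4-methylbenzenesulfonate)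
Conditions: TBSOTf, 2,6-lutidine, CH2Cl2, −78 → 0 °C
Reagents that add atoms: tert-butyldimethylsilyl trifluoromethanesulfonate, CC(C)(C)[Si](C)(C)OS(=O)(=O)C(F)(F)F
Why: Silyl ether formation with a silyl triflate and a hindered non-nucleophilic base is fast in the cold and never generates the alkoxide that could close onto either sulfonate.

Step 3
Reactants: 3 (S)-2-[(tert-butyldimethylsilyl)oxy]butane-1,4-diyl bis(4-methylbenzenesulfonate)
Product: 4 (S)-tert-butyl[(1,4-diiodobutan-2-yl)oxy]dimethylsilane
Conditions: NaI (6 equiv), butan-2-one, 80 °C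
Reagents that add atoms: sodium iodide, [Na+].[I-]
Why: Finkelstein reaction (SN2 at two primary carbons) exchanges both sulfonates for iodide without touching C2 and gives a bis-electrophile whose two ends differ strongly in rate.

Step 4
Reactants: 5 4,4-dimethoxycyclohexa-2,5-dien-1-one; 6 dimethylzinc
Product: 7 (R)-4,4-dimethoxy-5-methylcyclohex-2-en-1-one
Conditions: Cu(OTf)2 (2 mol %), O,O′-[(S)-1,1′-binaphthalene-2,2′-diyl] N,N-bis[(R)-1-phenylethyl]phosphoramidite (4 mol %), toluene, −25 °C; then aq. NH4Cl
Reagents that add atoms: none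
Why: Copper-catalysed asymmetric conjugate addition of a dialkylzinc desymmetrises the dienone, the chiral phosphoramidite–copper complex choosing one enantiotopic alkene face so that the methyl-bearing carbon is set as R, while the zinc enolate formed resists a second addition.

Step 5
Reactants: 7 (R)-4,4-dimethoxy-5-methylcyclohex-2-en-1-one; 4 (S)-tert-butyl[(1,4-diiodobutan-2-yl)oxy]dimethylsilane
Product: 9 (2S,5R,10R)-2-[(tert-butyldimethylsilyl)oxy]-9,9-dimethoxy-10-methylspiro[4.5]dec-7-en-6-one, via monoalkylated iodo ketone 8 (not isolated)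
Conditions: LiN(iPr)2 (1.05 equiv), THF, −78 °C; 4, DMPU, −78 → −10 °C; then LiN(iPr)2 (1.2 equiv), −78 °C → rt
Reagents that add atoms: none
Why: Kinetic α′-enolate alkylation followed by 5-exo-tet enolate cyclisation, in which the first enolate attacks the unhindered CH2CH2–I end (C4) and, after re-enolisation, the β-silyloxy CH2–I end (C1) closes ring B on the enolate face anti to the neighbouring C10 methyl, placing C1 trans and C4 cis to that methyl and so fixing the spiro centre C5, with C2 carried in unchanged from 4.

Step 6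
Reactants: 10 (tributylstannyl)methanol
Product: 11 tributyl{[(4-methoxybenzyl)oxy]methyl}stannane
Conditions: NaH, 4-methoxybenzyl chloride, Bu4NI (cat.), THF/DMF, 0 °C → rt
Reagents that add atoms: 4-methoxybenzyl chloride, COc1ccc(CCl)cc1
Why: Williamson ether synthesis of a primary alkoxide with a reactive benzylic chloride.

Step 7
Reactants: 9 (2S,5R,10R)-2-[(tert-butyldimethylsilyl)oxy]-9,9-dimethoxy-10-methylspiro[4.5]dec-7-en-6-one; 11 tributyl{[(4-methoxybenzyl)oxy]methyl}stannane
Product: 13 2-(TBSO)-9,9-dimethoxy-6-(PMBOCH2)-10β-methylspiro[4.5]dec-7-en-6-ol (both C6 epimers), via alkoxymethyllithium 12 (not isolated)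
Conditions: 11 (1.5 equiv), n-BuLi (1.4 equiv), THF, −78 °C; then 9, −78 °C; aq. NH4Cl
Reagents that add atoms: none
Why: Tin–lithium exchange gives an α-alkoxymethyllithium that adds 1,2 to the non-enolisable C6 carbonyl of the enone, and the configuration of the new carbinol centre is left open because C6 becomes trigonal again in step 8.

Step 8
Reactants: 13 2-(TBSO)-9,9-dimethoxy-6-(PMBOCH2)-10β-methylspiro[4.5]dec-7-en-6-ol
Product: 14 2-(TBSO)-9,9-dimethoxy-6-(PMBOCH2)-10β-methylspiro[4.5]dec-6-en-8-one
Conditions: C5H5NH[CrO3Cl] (pyridinium chlorochromate, 2.5 equiv), NaOAc, 4 Å molecular sieves, CH2Cl2, 0 °C → rt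
Reagents that add atoms: pyridinium chlorochromate, [O-][Cr](=O)(=O)Cl.c1cc[nH+]cc1
Why: Babler–Dauben oxidative transposition, in which the chromate ester of the tertiary allylic alcohol undergoes a [3,3] shift to C8 and is oxidised there, moving the carbonyl to C8 and the alkene to C6=C7 with C11 in place, with no stereocentre formed and with buffer and sieves protecting the allylic ketal of the substrate.

Step 9
Reactants: 14 2-(TBSO)-9,9-dimethoxy-6-(PMBOCH2)-10β-methylspiro[4.5]dec-6-en-8-one
Product: 15 2-(TBSO)-9,9-dimethoxy-6-(PMBOCH2)-10β-methylspiro[4.5]dec-6-en-8β-ol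
Conditions: NaBH4, CeCl3·7H2O, MeOH, −78 → −40 °C
Reagents that add atoms: none
Why: Luche 1,2-reduction of the enone, in which hydride attacks the C8 carbonyl from the face opposite the C10 methyl (the sense by which carvone gives cis-carveol), so the hydroxyl is set β, cis to the methyl.

Step 10
Reactants: 15 2-(TBSO)-9,9-dimethoxy-6-(PMBOCH2)-10β-methylspiro[4.5]dec-6-en-8β-ol
Product: 16 2-(TBSO)-8β-hydroxy-6-(PMBOCH2)-10β-methylspiro[4.5]dec-6-en-9-one
Conditions: PPTS (0.3 equiv), acetone/H2O (10:1), rt, short contact; crude product used at once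
Reagents that add atoms: water, O
Why: Acid-catalysed ketal hydrolysis through the oxocarbenium ion is orders of magnitude faster than enolisation of the α-hydroxy ketone it releases, so weak acid and brief exposure should unmask the C9 ketone without ketol shift, alkene migration or loss of the silyl ether.

Step 11
Reactants: 16 2-(TBSO)-8β-hydroxy-6-(PMBOCH2)-10β-methylspiro[4.5]dec-6-en-9-one
Product: 17 2-(TBSO)-6-(PMBOCH2)-10β-methylspiro[4.5]dec-6-ene-8β,9α-diol
Conditions: Me4NBH(OAc)3, MeCN/AcOH (1:1), −30 °C
Reagents that add atoms: none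
Why: Hydroxyl-directed reduction with a triacetoxyborohydride (Evans–Saksena type), in which the C8 hydroxyl binds boron and delivers hydride to the C9 carbonyl on its own β face, so the new hydroxyl is α, trans to both the C8 hydroxyl and the C10 methyl.

Step 12
Reactants: 17 2-(TBSO)-6-(PMBOCH2)-10β-methylspiro[4.5]dec-6-ene-8β,9α-diol
Product: 18 2-(TBSO)-8β,9α-(isopropylidenedioxy)-6-(PMBOCH2)-10β-methylspiro[4.5]dec-6-ene (trans-fused acetonide)
Conditions: 2-methoxypropene, PPTS (cat.), CH2Cl2, 0 °C → rt
Reagents that add atoms: 2-methoxypropene, COC(C)=C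
Why: Kinetic acetonide formation with an enol ether, in which one hydroxyl adds to the protonated enol ether and its neighbour displaces methanol, a mode known to close trans-fused dioxolanes on trans-cyclohexane-1,2-diols, with no stereocentre changed.

Step 13
Reactants: 18 2-(TBSO)-8β,9α-(isopropylidenedioxy)-6-(PMBOCH2)-10β-methylspiro[4.5]dec-6-ene
Product: 19 8β,9α-(isopropylidenedioxy)-6-(PMBOCH2)-10β-methylspiro[4.5]dec-6-en-2-ol
Conditions: Bu4NF, THF, 0 °C → rt
Reagents that add atoms: none
Why: Fluoride-mediated desilylation cleaves the only silyl ether, while the acetonide and the benzylic ether are inert to fluoride and the C2–O bond is not broken.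

Step 14
Reactants: 19 8β,9α-(isopropylidenedioxy)-6-(PMBOCH2)-10β-methylspiro[4.5]dec-6-en-2-ol; 20 bromoacetyl bromide
Product: 21 8β,9α-(isopropylidenedioxy)-6-(PMBOCH2)-10β-methylspiro[4.5]dec-6-en-2-yl bromoacetate
Conditions: NaHCO3, MeCN, 0 °C
Reagents that add atoms: none
Why: O-acylation of the secondary alcohol by an acyl bromide with solid bicarbonate as acid scavenger is mild enough for the acetonide and retains the C2 configuration because only the O–H bond reacts.

Step 15
Reactants: 21 8β,9α-(isopropylidenedioxy)-6-(PMBOCH2)-10β-methylspiro[4.5]dec-6-en-2-yl bromoacetate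
Product: 22 8β,9α-(isopropylidenedioxy)-6-(PMBOCH2)-10β-methylspiro[4.5]dec-6-en-2-yl diazoacetate
Conditions: TsNHNHTs (2 equiv), DBU (5 equiv), THF, 0 °C
Reagents that add atoms: N,N′-ditosylhydrazine, Cc1ccc(cc1)S(=O)(=O)NNS(=O)(=O)c1ccc(C)cc1
Why: The bromoacetate N-alkylates ditosylhydrazine and the base then expels two sulfinate ions to leave the diazo group (diazoacetate synthesis from bromoacetates), a cold non-acidic method suited to a sensitive secondary ester.

Step 16
Reactants: 22 8β,9α-(isopropylidenedioxy)-6-(PMBOCH2)-10β-methylspiro[4.5]dec-6-en-2-yl diazoacetate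
Product: 23 cis-fused tricyclic γ-lactone (new C3–C12 bond; O–C2 and C12–C3 on the ring-B face toward C6; C12 is CH2; 8,9-acetonide and C11–OPMB retained)
Conditions: Rh2(5R-MEPY)4 (1 mol %), CH2Cl2, 40 °C, 22 added over 10 h by syringe pump
Reagents that add atoms: none
Why: The dirhodium carboxamidate extrudes N2 from 22 to give an electrophilic rhodium carbene, which inserts through a concerted three-centre transition state, with retention, into the C3–H bond and so forms C3–C12. The closest known reaction type is the dirhodium carboxamidate-catalysed intramolecular C–H insertion of cycloalkyl diazoacetates, which gives cis-fused γ-butyrolactones. Ring C closes as a five-membered ring by 1,5-insertion (C12 and C3 are linked through C13, the ester oxygen and C2), the ring size these acceptor carbenes prefer over four- or six-membered alternatives. The new stereocentre C3 is set by C2: only the C3–H bond cis to the C2 oxygen can reach the carbene, and a trans-fused oxabicyclo[3.3.0]octanone is too strained to form, so C12 ends on the ring-B face turned toward C6. The step needs site selectivity for C3–H over the cis C1–H and chemoselectivity over the ring-A alkene and the anisyl ring: C1 is neopentyl beside quaternary C5 and screened by the C6 side chain, the matched catalyst enantiomer adds to this bias, the hindered trisubstituted C6=C7 bond could be reached only through a bridged seven-membered lactone, and carboxamidate ligands make the carbene selective for γ-lactone formation over remote cyclopropanation or arene addition. Slow addition keeps the diazo ester dilute and suppresses carbene dimerisation.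

Step 17
Reactants: 23 cis-fused tricyclic γ-lactone; 24 N,N-dimethylmethyleneiminium iodide (Eschenmoser's salt)
Product: 27 12-methylene lactone with C11–OPMB and 8,9-acetonide, via Mannich base 25 (not isolated), via trimethylammonium iodide 26 (not isolated)
Conditions: LiN(iPr)2, THF, −78 °C; 24, −78 °C → rt; then MeI, MeOH, rt; then aq. NaHCO3, CH2Cl2, rt
Reagents that add atoms: none
Why: α-Methylenation of a lactone by Mannich reaction of its lithium enolate with Eschenmoser's salt, N-methylation and base-induced β-elimination of trimethylamine, in which the transient centre at C12 disappears and no other stereocentre is acidic.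

Step 18
Reactants: 27 12-methylene lactone with C11–OPMB and 8,9-acetonide
Product: 28 12-methylene lactone with free C11–OH and 8,9-acetonide
Conditions: DDQ (1.2 equiv), CH2Cl2/pH 7 phosphate buffer (10:1), 0 °C
Reagents that add atoms: none
Why: Oxidative cleavage of the 4-methoxybenzyl ether by DDQ (hydride abstraction from the electron-rich benzylic position, then hydrolysis of the oxocarbenium ion) under buffered conditions spares the acid-labile acetonide, the methylene lactone and the ring alkene.

Step 19
Reactants: 28 12-methylene lactone with free C11–OH and 8,9-acetonide; 29 angelic acid [(Z)-2-methylbut-2-enoic acid]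
Product: 31 C11 angelate of 28 [(Z)-2-methylbut-2-enoate], via mixed anhydride 30 (not isolated)
Conditions: 29, 2,4,6-trichlorobenzoyl chloride, Et3N, toluene, rt; then 28, toluene, 80 °C
Reagents that add atoms: none
Why: Yamaguchi-type acylation, in which the primary allylic alcohol attacks the less hindered angeloyl carbonyl of the preformed mixed anhydride without a nucleophilic catalyst, avoiding the addition–elimination path that turns angelates (Z) into tiglates (E) and sparing the methylene lactone.

Step 20
Reactants: 31 C11 angelate of 28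
Product: 32 target CNP0224912.1 (2R,3R,5R,8S,9S,10R in the locants used here; 8β,9α-diol, C11 angelate, 12-methylene lactone)
Conditions: AcOH/H2O (4:1), 40 °C
Reagents that add atoms: none
Why: Acid-catalysed hydrolysis of the strained trans-fused acetonide proceeds in weak aqueous acid that neither ionises the allylic ester nor isomerises the angelate, and all C–O bonds to the ring stay intact.

Compound list

1 | (S)-butane-1,2,4-triol | OCC[C@H](O)CO | starting material
2 | (S)-2-hydroxybutane-1,4-diyl bis(4-methylbenzenesulfonate) | Cc1ccc(cc1)S(=O)(=O)OCC[C@H](O)COS(=O)(=O)c1ccc(C)cc1 | intermediate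
3 | (S)-2-[(tert-butyldimethylsilyl)oxy]butane-1,4-diyl bis(4-methylbenzenesulfonate) | Cc1ccc(cc1)S(=O)(=O)OCC[C@H](O[Si](C)(C)C(C)(C)C)COS(=O)(=O)c1ccc(C)cc1 | intermediate
4 | (S)-tert-butyl[(1,4-diiodobutan-2-yl)oxy]dimethylsilane | ICC[C@H](O[Si](C)(C)C(C)(C)C)CI | intermediate
5 | 4,4-dimethoxycyclohexa-2,5-dien-1-one | COC1(OC)C=CC(=O)C=C1 | starting material
6 | dimethylzinc | C[Zn]C | starting material
7 | (R)-4,4-dimethoxy-5-methylcyclohex-2-en-1-one | COC1(OC)C=CC(=O)C[C@H]1C | intermediate
8 | (5R)-6-[(3S)-3-(tert-butyldimethylsilyloxy)-4-iodobutyl]-4,4-dimethoxy-5-methylcyclohex-2-en-1-one (C6 not defined; not isolated) | COC1(OC)C=CC(=O)C(CC[C@H](O[Si](C)(C)C(C)(C)C)CI)[C@H]1C | intermediate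
9 | (2S,5R,10R)-2-[(tert-butyldimethylsilyl)oxy]-9,9-dimethoxy-10-methylspiro[4.5]dec-7-en-6-one | CC(C)(C)[Si](C)(C)O[C@@H]2C[C@@]3(CC2)C(=O)C=CC(OC)(OC)[C@@H]3C | intermediate
10 | (tributylstannyl)methanol | CCCC[Sn](CCCC)(CCCC)CO | starting material
11 | tributyl{[(4-methoxybenzyl)oxy]methyl}stannane | CCCC[Sn](CCCC)(CCCC)COCc1ccc(OC)cc1 | intermediate
12 | {[(4-methoxybenzyl)oxy]methyl}lithium (not isolated) | [Li]COCc1ccc(OC)cc1 | intermediate
13 | 2-(TBSO)-9,9-dimethoxy-6-(PMBOCH2)-10β-methylspiro[4.5]dec-7-en-6-ol (both C6 epimers) | CC(C)(C)[Si](C)(C)O[C@@H]2C[C@@]3(CC2)C(O)(COCc5ccc(OC)cc5)C=CC(OC)(OC)[C@@H]3C | intermediate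
14 | 2-(TBSO)-9,9-dimethoxy-6-(PMBOCH2)-10β-methylspiro[4.5]dec-6-en-8-one | CC(C)(C)[Si](C)(C)O[C@@H]2C[C@@]3(CC2)C(COCc5ccc(OC)cc5)=CC(=O)C(OC)(OC)[C@@H]3C | intermediate
15 | 2-(TBSO)-9,9-dimethoxy-6-(PMBOCH2)-10β-methylspiro[4.5]dec-6-en-8β-ol | CC(C)(C)[Si](C)(C)O[C@@H]2C[C@@]3(CC2)C(COCc5ccc(OC)cc5)=C[C@H](O)C(OC)(OC)[C@@H]3C | intermediate
16 | 2-(TBSO)-8β-hydroxy-6-(PMBOCH2)-10β-methylspiro[4.5]dec-6-en-9-one | CC(C)(C)[Si](C)(C)O[C@@H]2C[C@@]3(CC2)C(COCc5ccc(OC)cc5)=C[C@H](O)C(=O)[C@@H]3C | intermediate
17 | 2-(TBSO)-6-(PMBOCH2)-10β-methylspiro[4.5]dec-6-ene-8β,9α-diol | CC(C)(C)[Si](C)(C)O[C@@H]2C[C@@]3(CC2)C(COCc5ccc(OC)cc5)=C[C@H](O)[C@@H](O)[C@@H]3C | intermediate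
18 | 2-(TBSO)-8β,9α-(isopropylidenedioxy)-6-(PMBOCH2)-10β-methylspiro[4.5]dec-6-ene | CC(C)(C)[Si](C)(C)O[C@@H]2C[C@@]3(CC2)C(COCc5ccc(OC)cc5)=C[C@H](OC(C)(C)O4)[C@@H]4[C@@H]3C | intermediate
19 | 8β,9α-(isopropylidenedioxy)-6-(PMBOCH2)-10β-methylspiro[4.5]dec-6-en-2-ol | O[C@@H]2C[C@@]3(CC2)C(COCc5ccc(OC)cc5)=C[C@H](OC(C)(C)O4)[C@@H]4[C@@H]3C | intermediate
20 | bromoacetyl bromide | BrCC(Br)=O | starting material
21 | 8β,9α-(isopropylidenedioxy)-6-(PMBOCH2)-10β-methylspiro[4.5]dec-6-en-2-yl bromoacetate | BrCC(=O)O[C@@H]2C[C@@]3(CC2)C(COCc5ccc(OC)cc5)=C[C@H](OC(C)(C)O4)[C@@H]4[C@@H]3C | intermediate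
22 | 8β,9α-(isopropylidenedioxy)-6-(PMBOCH2)-10β-methylspiro[4.5]dec-6-en-2-yl diazoacetate (key-step precursor) | [N-]=[N+]=CC(=O)O[C@@H]2C[C@@]3(CC2)C(COCc5ccc(OC)cc5)=C[C@H](OC(C)(C)O4)[C@@H]4[C@@H]3C | intermediate
23 | cis-fused tricyclic γ-lactone lacking the methylene (key-step product; C11–OPMB; 8,9-acetonide) | C1C(=O)O[C@@H]2C[C@@]3(C[C@H]12)C(COCc5ccc(OC)cc5)=C[C@H](OC(C)(C)O4)[C@@H]4[C@@H]3C | intermediate
24 | N,N-dimethylmethyleneiminium iodide (Eschenmoser's salt) | C=[N+](C)C.[I-] | starting material
25 | 12-[(dimethylamino)methyl] lactone (C12 epimers; not isolated) | CN(C)CC1C(=O)O[C@@H]2C[C@@]3(C[C@H]12)C(COCc5ccc(OC)cc5)=C[C@H](OC(C)(C)O4)[C@@H]4[C@@H]3C | intermediate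
26 | 12-[(trimethylammonio)methyl] lactone iodide (not isolated) | C[N+](C)(C)CC1C(=O)O[C@@H]2C[C@@]3(C[C@H]12)C(COCc5ccc(OC)cc5)=C[C@H](OC(C)(C)O4)[C@@H]4[C@@H]3C.[I-] | intermediate
27 | 12-methylene lactone with C11–OPMB and 8,9-acetonide | C=C1C(=O)O[C@@H]2C[C@@]3(C[C@H]12)C(COCc5ccc(OC)cc5)=C[C@H](OC(C)(C)O4)[C@@H]4[C@@H]3C | intermediate
28 | 12-methylene lactone with free C11–OH and 8,9-acetonide | C=C1C(=O)O[C@@H]2C[C@@]3(C[C@H]12)C(CO)=C[C@H](OC(C)(C)O4)[C@@H]4[C@@H]3C | intermediate
29 | angelic acid, (Z)-2-methylbut-2-enoic acid | C/C=C(/C)C(=O)O | starting material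
30 | angelic 2,4,6-trichlorobenzoic anhydride (not isolated) | C/C=C(/C)C(=O)OC(=O)c1c(Cl)cc(Cl)cc1Cl | intermediate
31 | C11 angelate of 28 (8,9-acetonide) | C=C1C(=O)O[C@@H]2C[C@@]3(C[C@H]12)C(COC(=O)/C(C)=C\C)=C[C@H](OC(C)(C)O4)[C@@H]4[C@@H]3C | intermediate
32 | CNP0224912.1 | C=C1C(=O)O[C@@H]2C[C@@]3(C[C@H]12)C(COC(=O)/C(C)=C\C)=C[C@H](O)[C@@H](O)[C@@H]3C | target

Total step count: 20. Longest linear sequence: 18 steps (steps 1–3, 5, 7–20). The enone branch (step 4) and the stannane branch (step 6) join at steps 5 and 7.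

Steps most likely to fail

Step 16. The insertion may be shared between the C3–H and C1–H methylenes that flank C2, or the carbene may couple with itself instead of inserting. The fallback sets out from alcohol 19 and comes back at methylene lactone 27, so it replaces steps 14 to 17. Alcohol 19 is esterified with diethylphosphonoacetic acid (DCC, DMAP, CH2Cl2) to the phosphonoacetate F1. Diazo transfer with 4-acetamidobenzenesulfonyl azide and DBU in MeCN gives the α-diazo phosphonoacetate F2. Rh2(OAc)4 in refluxing CH2Cl2 closes the cis-fused α-phosphono lactone F3 by the same 1,5-insertion. A Horner–Wadsworth–Emmons reaction of F3 with paraformaldehyde and KOtBu (THF, 0 °C) then gives 27. The acceptor/acceptor carbene is bulkier and reacts through a later transition state, so it should respond more strongly to the steric difference between C3 and neopentyl C1 and is little prone to dimerisation; insertion of α-diazo phosphonoacetates followed by olefination is known chemistry.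

Step 8. The acidic chromium reagent may ionise the allylic ketal before the [3,3] shift, or the shift toward C8, which sits beside the quaternary ketal carbon, may stall. The fallback sets out from tertiary alcohol 13 and comes back at enone 14. Ph3SiOReO3 (cat.) in Et2O at −50 → 0 °C isomerises 13, through the allyl perrhenate, to the secondary allylic alcohols F4 (C8 epimers) in a redox-neutral 1,3-transposition. MnO2 in CH2Cl2 at rt then oxidises F4 to 14, so the rearrangement and the oxidation are separated and no acidic oxidant meets the allylic ketal.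

Step 5. The enolate may fail to discriminate cleanly between the two iodides, or intermolecular alkylation may outrun the second enolisation and ring closure. The fallback sets out from bis-sulfonate 3 and enone 7 and comes back at spiro enone 9. Compound 3 with NaI (1.0 equiv, acetone, rt) gives the iodo tosylate F5 by exchange at the unhindered C4 sulfonate only, and any regioisomer is removed at this reagent stage. The lithium enolate of 7 (LiN(iPr)2, THF/DMPU, −78 → −10 °C) is alkylated by the iodide end of F5 to the keto tosylate F6, which is isolated. KOtBu in THF (0 °C → rt) then closes ring B to 9 by intramolecular enolate alkylation anti to the C10 methyl. The two C–C bonds are thus made in separate flasks with chemically different leaving groups.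

Further compounds

F1 | step 16 | 8β,9α-(isopropylidenedioxy)-6-(PMBOCH2)-10β-methylspiro[4.5]dec-6-en-2-yl (diethoxyphosphoryl)acetate | CCOP(=O)(OCC)CC(=O)O[C@@H]2C[C@@]3(CC2)C(COCc5ccc(OC)cc5)=C[C@H](OC(C)(C)O4)[C@@H]4[C@@H]3C
F2 | step 16 | 8β,9α-(isopropylidenedioxy)-6-(PMBOCH2)-10β-methylspiro[4.5]dec-6-en-2-yl diazo(diethoxyphosphoryl)acetate | CCOP(=O)(OCC)C(=[N+]=[N-])C(=O)O[C@@H]2C[C@@]3(CC2)C(COCc5ccc(OC)cc5)=C[C@H](OC(C)(C)O4)[C@@H]4[C@@H]3C
F3 | step 16 | cis-fused tricyclic γ-lactone with a diethoxyphosphoryl group on C12 (C12 epimers) | CCOP(=O)(OCC)C1C(=O)O[C@@H]2C[C@@]3(C[C@H]12)C(COCc5ccc(OC)cc5)=C[C@H](OC(C)(C)O4)[C@@H]4[C@@H]3C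
F4 | step 8 | 2-(TBSO)-9,9-dimethoxy-6-(PMBOCH2)-10β-methylspiro[4.5]dec-6-en-8-ol (C8 epimers) | CC(C)(C)[Si](C)(C)O[C@@H]2C[C@@]3(CC2)C(COCc5ccc(OC)cc5)=CC(O)C(OC)(OC)[C@@H]3C
F5 | step 5 | (S)-2-[(tert-butyldimethylsilyl)oxy]-4-iodobutyl 4-methylbenzenesulfonate | ICC[C@H](O[Si](C)(C)C(C)(C)C)COS(=O)(=O)c1ccc(C)cc1
F6 | step 5 | (S)-2-[(tert-butyldimethylsilyl)oxy]-4-[(6R)-5,5-dimethoxy-6-methyl-2-oxocyclohex-3-en-1-yl]butyl 4-methylbenzenesulfonate (ring C1 not defined) | COC1(OC)C=CC(=O)C(CC[C@H](O[Si](C)(C)C(C)(C)C)COS(=O)(=O)c2ccc(C)cc2)[C@H]1C
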